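If you repeat these four flasks, watch how far the substrate has gone at the reading and which way the activated form turns at its fork.

    substrate + activator → activated form (k1 = 0.010 /M/s, Ea1 = 61.0 kJ/mol)
    activated form → ring (k2 = 0.034 /s, Ea2 = 72.0 kJ/mol)
    substrate + activated form → open dimer (k3 = 0.0077 /M/s, Ea3 = 64.0 kJ/mol)
    activated form → decomposed reagent (k4 = 0.0082 /s, Ea4 = 68.0 kJ/mol)
    crystals ⇌ ring, rate k5*(cs5 - [ring]) while solid is left; crystals form when [ring] > cs5 (cs5 = 0.97 M, k5 = 0.28 /s)
    (constants at 5 °C)

common to all: substrate 2.0 M; activator 1.10 equiv; time 25 s
- north-west: temperature −20 °C
- south: temperature 55 °C
- north-east: temperature 5 °C
- west: temperature 30 °C

- percent here means substrate units held: one open dimer counts as two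
- what is said of ring includes crystals
- crystals is a solid; its amount is given per volume of the solution
- constants are those at 5 °C; use the activation energies for any other temperature

- which flask leads in amount of ring, in percent of the substrate charged ("all alike" within 1.5 percentage points) (north-west / south / north-east / west / all alike)
- how much ring is there at the end, in percent of the substrate charged: north-west
- how much ring is there at the end, in percent of the substrate charged: south
- how much ring is there at the end, in percent of the substrate charged: north-east
- how much ring is there at the end, in percent of the substrate charged: west

**The fork.** I follow one activated molecule. Let c be the closure constant, d the decomposition constant, and g the dimer constant times [substrate]. The molecule closes, decomposes or takes a second substrate into open dimer, in proportion c : d : g. With activated form in steady state, ring gained per substrate lost is c/(c + d + 2g), and the activator cancels. Summing from the charge down to empty, with g taken at the charge, gives c/(2g) · ln(1 + 2g/(c + d)). At 55 °C, c is 3.91 /s, d is 0.724 /s and g is 1.04 /s. So the ring share, the ring per substrate charged once the charge has passed the fork, is 0.696.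

**The ladder.** Substrate is the limiting reagent, with activator at 1.10 equiv. The activation time is one over the activation constant times [activator] at the start. Fastest stands closure in south, at 0.256 s, which is shorter than south's activation time of 0.817 s, so the steady state holds there and I expect 69.6% of ring. West's activation time of 5.16 s is shorter than the reading at 25 s, but activation slows as substrate and activator thin out, so I take its share, 65.6%, as a ceiling. That share is lower than south's, as closure has a higher activation energy than either side step.

**Cold rungs.** North-east's activation time of 45.5 s is longer than the reading, and north-west's 615 s is longer still. In north-west, activated form then grows nearly linearly with time and ring with its square. Ring is then half the squared time over the product of activation and closure times. North-west's closure time is 636 s, which gives 0.0798%. In north-east, activated form has a loss time, one over the sum of c, d and g, of 17.4 s, which is shorter than the reading, so the same product overstates and gives a ceiling of 23.4%. My pick is south.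

**The forecast.** It names south, with 0.08% north-west, 70% south, 11.5% north-east and 58% west, on the ground that “ring closure has the highest activation energy and so gains on the side reactions”. For west and north-east it gives figures where I hold ceilings.

**The run.** Ring stands at 0.0759% north-west, 71.1% south, 11.2% north-east and 58.7% west, so south leads. South's 71.1%, beside its share of 69.6%, falls short of the charge because of both side steps acting together. Without the dimer step the share reduces to c/(c + d), or 84.4%, and the run with that step struck out reaches 83.9%. Striking decomposition instead reaches 82.3%. West, read at 250 s, has the share 65.6% against a ring reading of 67.8%.

The rate constants are made up; the flask was simulated.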